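Numbering: chain C1–C15 of the pentadeca-1,6,11-triene (C10 = quaternary carbon, C13 = allylic CHMe); ring C1′–C6′ (C1′ on C15, C2′ = CMe2, C3′ = CHMe, C6′ = C=CH2).
Cuts: C10–C11 (allylic substitution: alkyne 19 + C16 phosphate 26), then C14–C15 (alkyl–alkyl coupling), then the ring bonds C3′–C4′ and C1′–C2′ together.
Enabling feature: C2′(CH3)2–C3′H(CH3) is an intact 2-methylbut-2-ene, and C4′–C5′–C6′(=CH2)–C1′–C15, with C15 raised to an acyl group, is a 3-methylpenta-2,4-dienoyl unit; the ring is therefore a formal [4+2] adduct of a bulk C5 alkene and an electron-poor diene.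
Forward: dienoyl imide (steps 1–2), ring (step 3), alkene shift and side chain to alkyne 19 (steps 4–11); farnesol to phosphate 26 (steps 12–17); union and quaternary carbon in step 18.
Stereochemistry: C1′ from the oxazolidinone auxiliary, C3′ relative to it in the annulation; C13 from (S)-3-bromo-2-methylpropan-1-ol; C3 and C10 from two catalyst-controlled SN2′ substitutions; 6E from farnesol, 11E from syn-hydroalumination.

Key step: step 3

Remark on the chemistry: ligand L1 (step 15, a binaphthol-derived bis(1-arylethyl)amine phosphoramidite) and carbene precursor L2 (step 18, an N-aryl-N′-(2-sulfonatoaryl)imidazolinium salt) are taken as the antipodes that give 10S in 24 and the S quaternary carbon in 28, to be confirmed on a model substrate; farnesol is the pure 2E,6E isomer.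

Step 1
Reactants: 1 but-2-ynoic acid; 2 (4S)-4-benzyl-1,3-oxazolidin-2-one
Product: 4 (4S)-4-benzyl-3-(but-2-ynoyl)-1,3-oxazolidin-2-one, via but-2-ynoic pivalic anhydride 3 (not isolated)
Conditions: PivCl, Et3N, THF, −20 °C; then 2, LiCl, −20 °C → rt
Reagents that add atoms: none
Why: N-acylation of the oxazolidinone by the mixed pivalic anhydride under LiCl/Et3N activation is a standard, base-mild route to unsaturated N-acyl oxazolidinones and leaves the ynoyl group untouched.

Step 2
Reactants: 4 (4S)-4-benzyl-3-(but-2-ynoyl)-1,3-oxazolidin-2-one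
Product: 5 (4S)-4-benzyl-3-[(2E)-3-methylpenta-2,4-dienoyl]-1,3-oxazolidin-2-one
Conditions: CH2=CHMgBr, CuBr·SMe2 (1.3 equiv each), THF, −78 °C; then 4, −78 °C; aq NH4Cl, −78 °C
Reagents that add atoms: vinylmagnesium bromide, C=C[Mg]Br
Why: Syn-carbocupration of the ynoyl imide puts the vinyl group on the β-carbon cis to the α-hydrogen, and protonation of the alkenylcopper with retention gives the 2E dienoyl imide, whose acyl group is trans to the vinyl group as the ring closure requires.

Step 3
Reactants: 5 (4S)-4-benzyl-3-[(2E)-3-methylpenta-2,4-dienoyl]-1,3-oxazolidin-2-one; 6 2-methylbut-2-ene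
Product: 7 (4S)-4-benzyl-3-{[(1R,5S)-2,5,6,6-tetramethylcyclohex-2-en-1-yl]carbonyl}-1,3-oxazolidin-2-one
Conditions: 6 (15 equiv), Me2AlCl (2.0 equiv), CH2Cl2, −78 → −30 °C
Reagents that add atoms: none
Why: Proposed new method: chelation of both imide carbonyls by Me2Al+ (from 2 equiv of Me2AlCl) turns the 3-methylpenta-2,4-dienoyl group into a vinylogous acceptor; its unsubstituted terminal CH2 is attacked by the CH carbon of 6 (Markovnikov sense, making C4–C5 of 7 and a tertiary cation at the CMe2 carbon), and the cation is captured by the α-carbon of the aluminium dienolate (making C1–C6), so that 6 acts as the two-carbon partner of a polar, asynchronous inverse-electron-demand Diels–Alder reaction. The closest known reaction types are the Me2AlCl-promoted Diels–Alder reactions of unsaturated N-acyl oxazolidinones, which engage π-nucleophiles of the strength of 6 at low temperature, the Lewis acid-promoted ene and [2+2] reactions of acrylates with trisubstituted alkenes, and the tert-alkylation of chelated imide enolates by tertiary carbocations. The one ring closes in the second bond-forming event, a 6-(enolexo) collapse of the enolate carbon onto the cation, the sum being a [4+2] cycloaddition across the termini of the s-cis diene. C1 is set by the auxiliary: in the s-cis chelate the benzyl group covers one face of the α-carbon and the new bond forms on the other, as in enolate alkylations of the same auxiliary, which here corresponds to 1R; C5 is set relative to C1, because addition of 6 is expected to be reversible and the half-chair closure keeps the C5 methyl pseudo-equatorial, which gives the cis (1R,5S) ring. The step needs δ- rather than β-attack (the β-carbon is fully substituted), α- rather than γ-closure (six- rather than four-membered ring) and closure rather than proton loss from the cation (low temperature, no base, excess 6), and any trans epimer is a diastereomer of 7 that can be removed by chromatography.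

Step 4
Reactants: 7 (4S)-4-benzyl-3-{[(1R,5S)-2,5,6,6-tetramethylcyclohex-2-en-1-yl]carbonyl}-1,3-oxazolidin-2-one
Product: 8 [(1R,5S)-2,5,6,6-tetramethylcyclohex-2-en-1-yl]methanol
Conditions: LiBH4, H2O (1 equiv), Et2O, 0 °C
Reagents that add atoms: none
Why: Hydride cleavage of the N-acyl oxazolidinone (auxiliary removal) gives the primary alcohol and returns 2, and the C1 stereocenter is not enolised under these conditions.

Step 5
Reactants: 8 [(1R,5S)-2,5,6,6-tetramethylcyclohex-2-en-1-yl]methanol
Product: 11 [(1R,3S)-2,2,3-trimethyl-6-methylidenecyclohexyl]methanol, via dipotassium alkoxide allylpotassium 9 (not isolated), via dipotassium allyltrimethoxyborate alkoxide 10 (not isolated)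
Conditions: n-BuLi, KOt-Bu (2.3 equiv each), hexane/THF, −78 → −20 °C; B(OMe)3, −78 °C; 1 M HCl, 0 °C
Reagents that add atoms: none
Why: Contra-thermodynamic alkene isomerisation: Schlosser-base metalation at the primary allylic methyl group (helped by the neighbouring alkoxide), boration at that terminus and SE2′ protonolysis of the allylborate at the ring carbon is the known way to turn a 1-methylcyclohexene into a methylenecyclohexane, and no stereocenter is touched.

Step 6
Reactants: 11 [(1R,3S)-2,2,3-trimethyl-6-methylidenecyclohexyl]methanol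
Product: 12 [(1R,3S)-2,2,3-trimethyl-6-methylidenecyclohexyl]methyl iodide
Conditions: I2, PPh3, imidazole, CH2Cl2, 0 °C → rt
Reagents that add atoms: iodine, II
Why: Appel-type iodination through the alkoxyphosphonium salt proceeds by SN2 at the CH2 group and leaves both ring stereocenters and the 1,1-disubstituted alkene alone.

Step 7
Reactants: 13 (2S)-3-bromo-2-methylpropan-1-ol
Product: 14 [(2S)-3-bromo-2-methylpropoxy](tert-butyl)dimethylsilane
Conditions: TBSCl, imidazole, DMF, rt
Reagents that add atoms: tert-butyldimethylsilyl chloride, CC(C)(C)[Si](C)(C)Cl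
Why: Standard silylation of the primary alcohol; the stereocenter is not at a reacting atom.

Step 8
Reactants: 12 [(1R,3S)-2,2,3-trimethyl-6-methylidenecyclohexyl]methyl iodide; 14 [(2S)-3-bromo-2-methylpropoxy](tert-butyl)dimethylsilane
Product: 16 tert-butyl(dimethyl){(2R)-2-methyl-4-[(1R,3S)-2,2,3-trimethyl-6-methylidenecyclohexyl]butoxy}silane, via [(2,2,3-trimethyl-6-methylidenecyclohexyl)methyl]magnesium iodide 15 (not isolated)
Conditions: Mg, THF, 40 °C; then 14 (1.5 equiv), Li2CuCl4 (5 mol %), NMP, THF, 0 °C → rt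
Reagents that add atoms: none
Why: Copper-catalysed alkyl–alkyl cross-coupling of a primary Grignard reagent with a primary alkyl bromide (Kochi-type, NMP-accelerated) joins C15 to C14; the methyl-bearing stereocenter of 14 is β to the reacting carbon and is carried through.

Step 9
Reactants: 16 tert-butyl(dimethyl){(2R)-2-methyl-4-[(1R,3S)-2,2,3-trimethyl-6-methylidenecyclohexyl]butoxy}silane
Product: 17 (2R)-2-methyl-4-[(1R,3S)-2,2,3-trimethyl-6-methylidenecyclohexyl]butan-1-ol
Conditions: TBAF, THF, rt
Reagents that add atoms: none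
Why: Fluoride cleavage of the silyl ether; nothing else in the molecule responds to TBAF.

Step 10
Reactants: 17 (2R)-2-methyl-4-[(1R,3S)-2,2,3-trimethyl-6-methylidenecyclohexyl]butan-1-ol
Product: 18 (2R)-2-methyl-4-[(1R,3S)-2,2,3-trimethyl-6-methylidenecyclohexyl]butanal
Conditions: Dess–Martin periodinane, CH2Cl2, 0 °C → rt
Reagents that add atoms: none
Why: Dess–Martin oxidation gives the α-branched aldehyde under non-basic conditions that should neither epimerise it nor move the exocyclic alkene.

Step 11
Reactants: 18 (2R)-2-methyl-4-[(1R,3S)-2,2,3-trimethyl-6-methylidenecyclohexyl]butanal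
Product: 19 (3R)-3-methyl-5-[(1R,3S)-2,2,3-trimethyl-6-methylidenecyclohexyl]pent-1-yne
Conditions: dimethyl (1-diazo-2-oxopropyl)phosphonate, K2CO3, MeOH, 0 °C → rt
Reagents that add atoms: dimethyl (1-diazo-2-oxopropyl)phosphonate, COP(=O)(OC)C(=[N+]=[N-])C(C)=O
Why: Ohira–Bestmann homologation (Seyferth–Gilbert type) converts the aldehyde into the terminal alkyne with one added carbon, and the mild carbonate conditions are expected to preserve the α-alkyl stereocenter.

Step 12
Reactants: 20 (2E,6E)-farnesol
Product: 21 tert-butyl(dimethyl){[(2E,6E)-3,7,11-trimethyldodeca-2,6,10-trien-1-yl]oxy}silane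
Conditions: TBSCl, imidazole, DMF, rt
Reagents that add atoms: tert-butyldimethylsilyl chloride, CC(C)(C)[Si](C)(C)Cl
Why: Standard silylation masks the allylic alcohol for the oxidation and Grignard steps.

Step 13
Reactants: 21 tert-butyl(dimethyl){[(2E,6E)-3,7,11-trimethyldodeca-2,6,10-trien-1-yl]oxy}silane
Product: 22 (2E,6E,10E)-12-{[tert-butyl(dimethyl)silyl]oxy}-2,6,10-trimethyldodeca-2,6,10-trien-1-ol
Conditions: SeO2 (10 mol %), t-BuOOH, salicylic acid (10 mol %), CH2Cl2, 0 °C → rt
Reagents that add atoms: tert-butyl hydroperoxide (oxygen donor, relayed by SeO2), CC(C)(C)OO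
Why: SeO2-catalysed allylic oxidation (ene reaction, then [2,3] shift) is selective for the E-methyl group of the terminal, most electron-rich trisubstituted alkene and gives the E allylic alcohol.

Step 14
Reactants: 22 (2E,6E,10E)-12-{[tert-butyl(dimethyl)silyl]oxy}-2,6,10-trimethyldodeca-2,6,10-trien-1-ol
Product: 23 {[(2E,6E,10E)-12-bromo-3,7,11-trimethyldodeca-2,6,10-trien-1-yl]oxy}(tert-butyl)dimethylsilane
Conditions: CBr4, PPh3, CH2Cl2, −30 → 0 °C
Reagents that add atoms: carbon tetrabromide, BrC(Br)(Br)Br
Why: Appel bromination converts the primary allylic alcohol into the bromide without allylic transposition at low temperature.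

Step 15
Reactants: 23 {[(2E,6E,10E)-12-bromo-3,7,11-trimethyldodeca-2,6,10-trien-1-yl]oxy}(tert-butyl)dimethylsilane
Product: 24 tert-butyl(dimethyl){[(2E,6E,10S)-3,7,10,11-tetramethyldodeca-2,6,11-trien-1-yl]oxy}silane
Conditions: MeMgBr (1.3 equiv), Cu(O2CC4H3S) (copper thiophene-2-carboxylate, 3 mol %), L1 (3.3 mol %), CH2Cl2, −78 °C
Reagents that add atoms: methylmagnesium bromide, C[Mg]Br
Why: Copper-catalysed asymmetric allylic alkylation with a Grignard reagent delivers methyl in the SN2′ sense to C10 of the 2-methyl-substituted E-allylic bromide, creating the isopropenyl end group and the C10 stereocenter, whose S configuration is fixed by the antipode of L1; the silyl ether and the other alkenes are inert.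

Step 16
Reactants: 24 tert-butyl(dimethyl){[(2E,6E,10S)-3,7,10,11-tetramethyldodeca-2,6,11-trien-1-yl]oxy}silane
Product: 25 (2E,6E,10S)-3,7,10,11-tetramethyldodeca-2,6,11-trien-1-ol
Conditions: TBAF, THF, rt
Reagents that add atoms: none
Why: Fluoride cleavage of the silyl ether frees the allylic alcohol without touching the alkenes or the stereocenter.

Step 17
Reactants: 25 (2E,6E,10S)-3,7,10,11-tetramethyldodeca-2,6,11-trien-1-ol
Product: 26 diethyl (2E,6E,10S)-3,7,10,11-tetramethyldodeca-2,6,11-trien-1-yl phosphate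
Conditions: ClP(O)(OEt)2, Et3N, DMAP (cat.), CH2Cl2, 0 °C
Reagents that add atoms: diethyl chlorophosphate, CCOP(=O)(Cl)OCC
Why: Phosphorylation of the allylic alcohol installs the leaving group needed for copper-catalysed allylic substitution; no stereo element is touched.

Step 18
Reactants: 19 (3R)-3-methyl-5-[(1R,3S)-2,2,3-trimethyl-6-methylidenecyclohexyl]pent-1-yne; 26 diethyl (2E,6E,10S)-3,7,10,11-tetramethyldodeca-2,6,11-trien-1-yl phosphate
Product: 28 (3S,6E,10S,11E,13R)-10-ethenyl-2,3,6,10,13-pentamethyl-15-[(1R,3S)-2,2,3-trimethyl-6-methylidenecyclohexyl]pentadeca-1,6,11-triene, via (E)-alkenyl(diisobutyl)aluminium 27 (not isolated)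
Conditions: 19 (1.3 equiv), i-Bu2AlH, hexanes, 55 °C; then 26, L2 (2.5 mol %), CuCl2·2H2O (5 mol %), THF, −15 °C
Reagents that add atoms: none
Why: Syn-hydroalumination of the terminal alkyne gives the E-alkenylalane, and NHC–copper-catalysed enantioselective allylic substitution (SN2′) transfers the alkenyl group with retention of geometry to C3 of the E-allylic phosphate, forming the vinyl-bearing quaternary carbon whose S configuration is set by the carbene antipode (reagent control; the distant stereocenters are not involved).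

Compound list
1 | but-2-ynoic acid | CC#CC(=O)O | starting material
2 | (4S)-4-benzyl-1,3-oxazolidin-2-one | O=C1N[C@@H](Cc2ccccc2)CO1 | starting material
3 | but-2-ynoic pivalic anhydride | CC#CC(=O)OC(=O)C(C)(C)C | intermediate (not isolated)
4 | (4S)-4-benzyl-3-(but-2-ynoyl)-1,3-oxazolidin-2-one | CC#CC(=O)N1[C@@H](Cc2ccccc2)COC1=O | intermediate
5 | (4S)-4-benzyl-3-[(2E)-3-methylpenta-2,4-dienoyl]-1,3-oxazolidin-2-one | C=C/C(C)=C/C(=O)N1[C@@H](Cc2ccccc2)COC1=O | intermediate
6 | 2-methylbut-2-ene | CC=C(C)C | starting material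
7 | (4S)-4-benzyl-3-{[(1R,5S)-2,5,6,6-tetramethylcyclohex-2-en-1-yl]carbonyl}-1,3-oxazolidin-2-one | O=C([C@@H]1C(C)=CC[C@H](C)C1(C)C)N1[C@@H](Cc2ccccc2)COC1=O | intermediate
8 | [(1R,5S)-2,5,6,6-tetramethylcyclohex-2-en-1-yl]methanol | OC[C@@H]1C(C)=CC[C@H](C)C1(C)C | intermediate
9 | dipotassium alkoxide allylpotassium derived from 8 | [K+].[K+].[O-]C[C@@H]1C([CH2-])=CC[C@H](C)C1(C)C | intermediate (not isolated)
10 | dipotassium allyltrimethoxyborate alkoxide derived from 9 | [K+].[K+].[O-]C[C@@H]1C(C[B-](OC)(OC)OC)=CC[C@H](C)C1(C)C | intermediate (not isolated)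
11 | [(1R,3S)-2,2,3-trimethyl-6-methylidenecyclohexyl]methanol | OC[C@@H]1C(=C)CC[C@H](C)C1(C)C | intermediate
12 | [(1R,3S)-2,2,3-trimethyl-6-methylidenecyclohexyl]methyl iodide | IC[C@@H]1C(=C)CC[C@H](C)C1(C)C | intermediate
13 | (2S)-3-bromo-2-methylpropan-1-ol | OC[C@H](C)CBr | starting material
14 | [(2S)-3-bromo-2-methylpropoxy](tert-butyl)dimethylsilane | CC(C)(C)[Si](C)(C)OC[C@H](C)CBr | intermediate
15 | {[(1R,3S)-2,2,3-trimethyl-6-methylidenecyclohexyl]methyl}magnesium iodide | I[Mg]C[C@@H]1C(=C)CC[C@H](C)C1(C)C | intermediate (not isolated)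
16 | tert-butyl(dimethyl){(2R)-2-methyl-4-[(1R,3S)-2,2,3-trimethyl-6-methylidenecyclohexyl]butoxy}silane | CC(C)(C)[Si](C)(C)OC[C@H](C)CC[C@@H]1C(=C)CC[C@H](C)C1(C)C | intermediate
17 | (2R)-2-methyl-4-[(1R,3S)-2,2,3-trimethyl-6-methylidenecyclohexyl]butan-1-ol | OC[C@H](C)CC[C@@H]1C(=C)CC[C@H](C)C1(C)C | intermediate
18 | (2R)-2-methyl-4-[(1R,3S)-2,2,3-trimethyl-6-methylidenecyclohexyl]butanal | O=C[C@H](C)CC[C@@H]1C(=C)CC[C@H](C)C1(C)C | intermediate
19 | (3R)-3-methyl-5-[(1R,3S)-2,2,3-trimethyl-6-methylidenecyclohexyl]pent-1-yne | C#C[C@H](C)CC[C@@H]1C(=C)CC[C@H](C)C1(C)C | intermediate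
20 | (2E,6E)-farnesol, (2E,6E)-3,7,11-trimethyldodeca-2,6,10-trien-1-ol | OC/C=C(\C)CC/C=C(\C)CCC=C(C)C | starting material
21 | tert-butyl(dimethyl){[(2E,6E)-3,7,11-trimethyldodeca-2,6,10-trien-1-yl]oxy}silane | CC(C)(C)[Si](C)(C)OC/C=C(\C)CC/C=C(\C)CCC=C(C)C | intermediate
22 | (2E,6E,10E)-12-{[tert-butyl(dimethyl)silyl]oxy}-2,6,10-trimethyldodeca-2,6,10-trien-1-ol | CC(C)(C)[Si](C)(C)OC/C=C(\C)CC/C=C(\C)CC/C=C(\C)CO | intermediate
23 | {[(2E,6E,10E)-12-bromo-3,7,11-trimethyldodeca-2,6,10-trien-1-yl]oxy}(tert-butyl)dimethylsilane | CC(C)(C)[Si](C)(C)OC/C=C(\C)CC/C=C(\C)CC/C=C(\C)CBr | intermediate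
24 | tert-butyl(dimethyl){[(2E,6E,10S)-3,7,10,11-tetramethyldodeca-2,6,11-trien-1-yl]oxy}silane | CC(C)(C)[Si](C)(C)OC/C=C(\C)CC/C=C(\C)CC[C@H](C)C(=C)C | intermediate
25 | (2E,6E,10S)-3,7,10,11-tetramethyldodeca-2,6,11-trien-1-ol | OC/C=C(\C)CC/C=C(\C)CC[C@H](C)C(=C)C | intermediate
26 | diethyl (2E,6E,10S)-3,7,10,11-tetramethyldodeca-2,6,11-trien-1-yl phosphate | CCOP(=O)(OCC)OC/C=C(\C)CC/C=C(\C)CC[C@H](C)C(=C)C | intermediate
27 | diisobutyl{(1E,3R)-3-methyl-5-[(1R,3S)-2,2,3-trimethyl-6-methylidenecyclohexyl]pent-1-en-1-yl}aluminium | CC(C)C[Al](CC(C)C)/C=C/[C@H](C)CC[C@@H]1C(=C)CC[C@H](C)C1(C)C | intermediate (not isolated)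
28 | (3S,6E,10S,11E,13R)-10-ethenyl-2,3,6,10,13-pentamethyl-15-[(1R,3S)-2,2,3-trimethyl-6-methylidenecyclohexyl]pentadeca-1,6,11-triene (CNP0293684.4) | C=C[C@@](C)(/C=C/[C@H](C)CC[C@@H]1C(=C)CC[C@H](C)C1(C)C)CC/C=C(\C)CC[C@H](C)C(=C)C | target

Total steps: 18. Longest linear sequence: 11 (steps 1–6, 8–11, 18).

Steps most likely to fail

1. Step 3 (Proposed new method). The tertiary cation may lose a proton instead of closing (ene-type diversion), the ring may close with poor control at the methyl-bearing carbon, or a methyl group may pass from aluminium to the activated dienoyl group. The fallback uses known chemistry, sets out from 25 and comes back at 19, so that steps 1–11 are not needed. Noyori-type asymmetric hydrogenation of the allylic alcohol of 25 (Ru(OAc)2[(S)-BINAP], H2, MeOH), expected by analogy with geraniol to give 3R and to leave the unfunctionalised alkenes alone, gives (3R,6E,10S)-3,7,10,11-tetramethyldodeca-6,11-dien-1-ol F1, whose C10 already has the configuration of the ring methyl carbon. Acid-promoted cation–olefin cyclisation (ClSO3H, 2-nitropropane, −78 °C), with protonation of the 1,1-disubstituted terminus and chair closure onto the 6E alkene with both substituents equatorial (the irone-type ring closure), should give the cis ring as its endocyclic isomer, (3R)-3-methyl-5-[(1R,5S)-2,5,6,6-tetramethylcyclohex-2-en-1-yl]pentan-1-ol F2. The alkene is moved out of the ring as in step 5, through the dipotassium alkoxide allylpotassium F3 and the dipotassium allyltrimethoxyborate alkoxide F4, to give (3R)-3-methyl-5-[(1R,3S)-2,2,3-trimethyl-6-methylidenecyclohexyl]pentan-1-ol F5. Dess–Martin oxidation gives (3R)-3-methyl-5-[(1R,3S)-2,2,3-trimethyl-6-methylidenecyclohexyl]pentanal F6, and one-pot enol sulfonate formation and elimination (C4F9SO2F, phosphazene base t-BuN=P(NMe2)3, DMF), through (3R)-3-methyl-5-[(1R,3S)-2,2,3-trimethyl-6-methylidenecyclohexyl]pent-1-en-1-yl nonafluorobutane-1-sulfonate F7, gives alkyne 19 with no change in carbon count.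

2. Step 5. Metalation may occur at the ring methylene, or the allylborate may be protonated at the exocyclic terminus, so that endocyclic isomers return. The fallback sets out from 8 and comes back at 11. The same metalation (through 9) is quenched with excess Me3SiCl to give the isolable and purifiable allylsilane trimethyl({(1S,5S)-5,6,6-trimethyl-2-[(trimethylsilyl)methyl]cyclohex-2-en-1-yl}methoxy)silane F8. Acid protodesilylation with allylic transposition (CF3CO2H, CH2Cl2, 0 °C; then K2CO3, MeOH) places the proton on the ring carbon and gives 11.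

3. Step 18. The α-branched terminal alkyne may be deprotonated by i-Bu2AlH instead of hydroaluminated, and isobutyl transfer or incomplete facial control may interfere when the quaternary carbon forms. The fallback sets out from 19 and comes back at 28. Hydroboration with pinacolborane under Cp2Zr(H)Cl catalysis gives the isolable 2-{(1E,3R)-3-methyl-5-[(1R,3S)-2,2,3-trimethyl-6-methylidenecyclohexyl]pent-1-en-1-yl}-4,4,5,5-tetramethyl-1,3,2-dioxaborolane F9. NHC–copper-catalysed allylic substitution of 26 with F9 (L2, CuCl, NaOMe, THF) then gives 28 without an organoaluminium stage.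

Further compounds
F1 | step 3 | (3R,6E,10S)-3,7,10,11-tetramethyldodeca-6,11-dien-1-ol | OCC[C@H](C)CC/C=C(\C)CC[C@H](C)C(=C)C
F2 | step 3 | (3R)-3-methyl-5-[(1R,5S)-2,5,6,6-tetramethylcyclohex-2-en-1-yl]pentan-1-ol | OCC[C@H](C)CC[C@@H]1C(C)=CC[C@H](C)C1(C)C
F3 | step 3 | dipotassium alkoxide allylpotassium derived from F2 | [K+].[K+].[O-]CC[C@H](C)CC[C@@H]1C([CH2-])=CC[C@H](C)C1(C)C
F4 | step 3 | dipotassium allyltrimethoxyborate alkoxide derived from F3 | [K+].[K+].[O-]CC[C@H](C)CC[C@@H]1C(C[B-](OC)(OC)OC)=CC[C@H](C)C1(C)C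
F5 | step 3 | (3R)-3-methyl-5-[(1R,3S)-2,2,3-trimethyl-6-methylidenecyclohexyl]pentan-1-ol | OCC[C@H](C)CC[C@@H]1C(=C)CC[C@H](C)C1(C)C
F6 | step 3 | (3R)-3-methyl-5-[(1R,3S)-2,2,3-trimethyl-6-methylidenecyclohexyl]pentanal | O=CC[C@H](C)CC[C@@H]1C(=C)CC[C@H](C)C1(C)C
F7 | step 3 | (3R)-3-methyl-5-[(1R,3S)-2,2,3-trimethyl-6-methylidenecyclohexyl]pent-1-en-1-yl nonafluorobutane-1-sulfonate | FC(F)(F)C(F)(F)C(F)(F)C(F)(F)S(=O)(=O)OC=C[C@H](C)CC[C@@H]1C(=C)CC[C@H](C)C1(C)C
F8 | step 5 | trimethyl({(1S,5S)-5,6,6-trimethyl-2-[(trimethylsilyl)methyl]cyclohex-2-en-1-yl}methoxy)silane | C[Si](C)(C)OC[C@@H]1C(C[Si](C)(C)C)=CC[C@H](C)C1(C)C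
F9 | step 18 | 2-{(1E,3R)-3-methyl-5-[(1R,3S)-2,2,3-trimethyl-6-methylidenecyclohexyl]pent-1-en-1-yl}-4,4,5,5-tetramethyl-1,3,2-dioxaborolane | CC1(C)OB(/C=C/[C@H](C)CC[C@@H]2C(=C)CC[C@H](C)C2(C)C)OC1(C)C
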